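The small charge of incoming ligand in the north-east run left 8.5% of complex with one exchanged at 4.0 h, so I asked what part of a charge stays there.

| setting | north-east | north-west | flask |
|---|---|---|---|
| starting complex | 0.50 M | 0.50 M | 0.50 M |
| incoming ligand | 0.34 equiv | 0.75 equiv | 0.500 equiv |
| leaving ligand | 5 equiv | 5 equiv | 5.00 equiv |
| remark | run made earlier | run made earlier |  |
| time |  |  | 4.0 h |

| north-east: time / h | north-east: complex with one exchanged / % | north-west: time / h | north-west: complex with one exchanged / % |
|---|---|---|---|
| 0.833 | 12.9 | 0.333 | 19.9 |
| 1.50 | 13.0 | 0.667 | 26.5 |
| 2.50 | 11.4 | 1.00 | 27.4 |
| 3.00 | 9.8 | 2.00 | 28.2 |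
| 4.00 | 8.5 | 4.00 | 26.6 |

(each reading ± 0.3 percentage points)

- a species is counted by the starting complex in it: one side product counts as two
- steps under discussion: starting complex + incoming ligand -> leaving ligand + complex with one exchanged; complex with two exchanged + incoming ligand -> leaving ligand + complex with three exchanged; starting complex <-> dormant form; complex with one exchanged + incoming ligand -> leaving ligand + complex with two exchanged; starting complex + complex with one exchanged -> side product

- equivalents of incoming ligand to starting complex, everything else as given, that leave most complex with one exchanged at 4.0 h
- the amount of complex with one exchanged then, in percent of the starting complex charged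
- the amount of complex with one exchanged with the amounts as given

I divided each reading at 4.0 h by the equivalents of incoming ligand charged. The north-east run gave 0.250. The north-west run gave 0.355, which is more.

I assumed that this share rises steadily with the charge between the two runs. The north-east share on the flask's 0.500 equiv then gives a floor of 12.5%, and the north-west share gives a ceiling of 17.7%.

To tighten this, I joined the two ends by a straight line, rising 0.255 per equivalent. At the flask's charge it reads 0.291. This is the keeping share, the part of the charged incoming ligand that stands as complex with one exchanged at 4.0 h. My figure was 14.5%.

For the best amount I had a floor of 26.6%, the north-west reading. That reading stood higher than the north-east one, so I looked for the best charge above 0.75 equiv, as an expectation and not as a bound.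

The forecast gave 15%, inside my bracket, and 30% at 1 equiv, above my floor. It came to that charge with “a bit more because extra ligand suppresses the side reaction”.

The flask gave 15.7%, inside the bracket. The best charge was 1.63 equiv, giving 39.0%, so the forecast's charge stood lower.

    starting complex + incoming ligand → leaving ligand + complex with one exchanged (k = 8.17 × 10⁻⁴ M⁻¹ s⁻¹)
    complex with two exchanged + incoming ligand → leaving ligand + complex with three exchanged (k = 6.84 × 10⁻⁵ M⁻¹ s⁻¹)
    starting complex ⇌ dormant form (K = 5.47, k = 5.99 × 10⁻⁵ s⁻¹)
    complex with one exchanged + incoming ligand → leaving ligand + complex with two exchanged (k = 7.18 × 10⁻⁵ M⁻¹ s⁻¹)
    starting complex + complex with one exchanged → side product (k = 6.82 × 10⁻⁴ M⁻¹ s⁻¹)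

The half-life of complex with one exchanged by its loss to side product alone, other concentrations as charged, was 0.56 h, short against 4.0 h. The flask's keeping share came to 0.314, against 0.291 from the line. A neighbour flask was charged with 0.200 equiv, below both runs. The line, carried beyond its two ends, gave it a share of 0.214, hence 4.29%, and the complex with one exchanged in that neighbour flask stood at 3.85%.

The runs were generated by integration from invented constants; the scatter is artificial.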